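**Retrosynthetic overview**
1. Locants (Stemona type): ring A = N4, C1–C3, C9a (2-pyrroline); ring B = N4, C5–C9, C9a (azepane); ring C = O, C8, C9, C10 (CH–Et), C11 (spiro ketal carbon); ring D = C11, C12 (CHOH), C13 (CHMe), C14 (C=O), O; ring E = lactone C18–C21 on C3.
2. Rings A and B close last, in one operation, from Boc-amino ketone chloride 29: amine release, condensation with the C3 ketone to a cyclic imine, N-alkylation by C5–Cl, loss of H-2. The ketone comes from a Fukuyama coupling that brings in ring E (thioester 27, from (2S,4S)-4-methylglutamic acid).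
3. Rings C and D form together in the key step, which makes the O–C8 bond: zerovalent-nickel ring expansion of acyl alkenyl cyclopropane 18 (ring C8–C9–C10, acyl carbon C11) to a dihydrofuran, then acid-induced protonation at C10 and spirolactonisation at C11.
4. Enabling feature: in ring C the ether oxygen and C8 are linked through C11–C10–C9, so the ketal carbon C11 with C10, C9 and C8 is an acyl cyclopropane in disguise. C11 is also the acyloxy carbon of lactone ring D, whose carboxyl C14 sits three atoms away and traps the C11 oxocarbenium ion.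
5. Cyclopropane 18 comes from bicyclic lactam 13 (sulfinimine addition, N-acylation, ring-closing metathesis, sulfonium-ylide cyclopropanation), then Grignard opening, lactate-triflate alkylation and enolate hydroxylation. Ring order: E (chiral pool), temporary lactam and cyclopropane, C + D, then A + B.

Key step: step 13

Remark on the chemistry: compounds 1, 2, 7, 10, 15 and 25 are taken as purchasable; in the locants above the target is 8R,9R,9aS,10S,11R,12R,13R,18S,20S.

**Step 1**
Reactants: 1 3-(tert-butyldiphenylsilyloxy)propanal; 2 (S)-2-methylpropane-2-sulfinamide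
Product: 3 (S,E)-N-sulfinyl aldimine of 1
Conditions: pyrrolidine (10 mol %), 4 Å MS, CH2Cl2, 25 °C
Reagents that add atoms: none
Why: Amine-catalysed condensation of the aldehyde with the sulfinamide (sulfinyl imine formation) gives the E-aldimine; no carbon stereocentre is formed and sulfur is untouched.

**Step 2**
Reactants: 3 (S,E)-N-sulfinyl aldimine
Product: 4 (S)-N-[(3S)-5-(tert-butyldiphenylsilyloxy)pent-1-en-3-yl]sulfinamide
Conditions: CH2=CHMgBr (THF solution), CH2Cl2, −78 → −40 °C; H2O
Reagents that add atoms: vinylmagnesium bromide, C=C[Mg]Br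
Why: 1,2-Addition of the Grignard reagent to the tert-butanesulfinyl aldimine in a non-coordinating solvent should pass through a six-membered chair transition state with magnesium on the sulfinyl oxygen, which delivers vinyl to one imine face and sets C9a as S.

**Step 3**
Reactants: 4 allylic sulfinamide
Product: 6 tert-butyl N-[(3S)-5-(tert-butyldiphenylsilyloxy)pent-1-en-3-yl]carbamate, via ammonium chloride 5 (not isolated)
Conditions: HCl (4 M, dioxane), MeOH, 0 °C; evaporate; Boc2O, Et3N, CH2Cl2, 25 °C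
Reagents that add atoms: di-tert-butyl dicarbonate, CC(C)(C)OC(=O)OC(=O)OC(C)(C)C
Why: Acidic methanolysis cleaves the N–S bond without touching C9a (the TBDPS ether tolerates brief HCl/MeOH) and Boc protection prepares the nitrogen for acylation.

**Step 4**
Reactants: 6 Boc-protected allylic amine; 7 2-methylidenebutanoyl chloride
Product: 8 N-Boc-N-(2-methylidenebutanoyl) allylic amine
Conditions: n-BuLi, THF, −78 °C; then 7, −78 → 0 °C
Reagents that add atoms: none
Why: N-Acylation of the lithiated carbamate by the acid chloride gives the imide-type diene needed for ring closure; no stereocentre is involved.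

**Step 5**
Reactants: 8 imide diene
Product: 9 tert-butyl (5S)-5-[2-(tert-butyldiphenylsilyloxy)ethyl]-3-ethyl-2-oxo-2,5-dihydro-1H-pyrrole-1-carboxylate
Conditions: second-generation Grubbs catalyst (5 mol %), PhMe, 80 °C
Reagents that add atoms: none
Why: Ring-closing metathesis of the monosubstituted and the 1,1-disubstituted alkene forms the five-membered unsaturated lactam with loss of ethene; C9a is not affected.

**Step 6**
Reactants: 10 (E)-1,4-dibromobut-2-ene
Product: 11 (E)-1-(benzyloxy)-4-bromobut-2-ene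
Conditions: BnOH, NaH, THF, 0 → 25 °C (10 in threefold excess)
Reagents that add atoms: benzyl alcohol, OCc1ccccc1
Why: Williamson ether synthesis with the dibromide in excess gives the mono-ether with the E geometry retained.

**Step 7**
Reactants: 11 allylic bromide
Product: 12 1-[(E)-4-(benzyloxy)but-2-en-1-yl]thiolan-1-ium bromide
Conditions: tetrahydrothiophene, acetone, 25 °C
Reagents that add atoms: tetrahydrothiophene, C1CCSC1
Why: SN2 S-alkylation of the sulfide by the primary allylic bromide gives the sulfonium salt.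

**Step 8**
Reactants: 9 unsaturated N-Boc lactam; 12 allylic sulfonium bromide
Product: 13 N-Boc 1-ethyl-6-alkenyl-3-azabicyclo[3.1.0]hexan-2-one (1S,4S,5R,6R)
Conditions: 12, LiHMDS, THF, −78 °C; then 9, −78 → −20 °C
Reagents that add atoms: none
Why: Corey–Chaykovsky-type cyclopropanation (Michael-initiated ring closure) of the allylic sulfonium ylide: conjugate addition to C9 should occur anti to the C9a side chain and enolate displacement of tetrahydrothiophene should place the alkenyl group exo, which sets C9 and C8 (trans) and the quaternary C10, the last being erased later.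

**Step 9**
Reactants: 13 bicyclic N-Boc lactam
Product: 14 cyclopropyl methyl ketone with free Boc-NH
Conditions: MeMgBr, THF, −78 → 0 °C; H2O
Reagents that add atoms: methylmagnesium bromide, C[Mg]Br
Why: Nucleophilic ring opening of the activated N-Boc lactam carbonyl by the Grignard reagent gives the methyl ketone (C11 with C12 as CH3); the carbamate anion released and the hindered ketone should prevent over-addition, and no stereocentre is touched.

**Step 10**
Reactants: 15 tert-butyl (R)-2-hydroxypropanoate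
Product: 16 tert-butyl (R)-2-(trifluoromethylsulfonyloxy)propanoate
Conditions: Tf2O, 2,6-lutidine, CH2Cl2, −78 → 0 °C
Reagents that add atoms: trifluoromethanesulfonic anhydride, O=S(=O)(OS(=O)(=O)C(F)(F)F)C(F)(F)F
Why: O-Sulfonylation of the α-hydroxy ester activates it for displacement; the stereocentre is not involved.

**Step 11**
Reactants: 14 methyl ketone; 16 lactate triflate
Product: 17 γ-keto tert-butyl ester (13R)
Conditions: LDA (2.2 equiv), THF, −78 °C; then 16, −78 → −40 °C; H2O
Reagents that add atoms: none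
Why: SN2 alkylation of the ketone enolate (the more basic site of the N,C-dianion) by the carbonyl-activated secondary triflate should proceed with inversion and set C13 as R.

**Step 12**
Reactants: 17 γ-keto ester
Product: 18 (12R,13R)-α-hydroxy ketone, the key-step substrate
Conditions: KHMDS (2.3 equiv), THF, −78 °C; then trans-3-phenyl-2-(phenylsulfonyl)oxaziridine, −78 °C; H2O
Reagents that add atoms: trans-3-phenyl-2-(phenylsulfonyl)oxaziridine, O=S(=O)(c1ccccc1)N1OC1c1ccccc1
Why: Davis enolate oxidation: only the C12 side of the ketone can enolise (C10 is quaternary), and the Z-enolate with C13–H eclipsing the enolate plane (allylic 1,3-strain) should be attacked anti to the tert-butoxycarbonyl group, giving the syn (12R,13R) ketol.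

**Step 13**
Reactants: 18 1-acyl-2-alkenylcyclopropane ketol
Product: 20 spiro ketal-lactone with rings C and D (3R,4R,5R,7R,8R,9S in spiro numbering), via dihydrofuran 19 (not isolated)
Conditions: Ni(cod)2 [bis(cycloocta-1,5-diene)nickel] (10 mol %), PhMe, 25 °C; then camphor-10-sulfonic acid (30 mol %), CH2Cl2, 25 → 40 °C, one flask
Reagents that add atoms: none
Why: Zerovalent nickel binds the alkenyl group and adds oxidatively to the strained C8–C10 bond with inversion at C8, giving an allylnickel/ketone-enolate ion pair whose enolate oxygen closes onto C8 anti to nickel, so strain release delivers dihydrofuran 19 with the new O–C8 bond; the sulfonic acid then protonates the enol ether at C10 and the C11 oxocarbenium ion is captured by the tert-butyl ester carbonyl, which loses 2-methylpropene to give the lactone. The closest known reactions are the nickel-catalysed rearrangement of 1-acyl-2-vinylcyclopropanes to 4,5-dihydrofurans (a metal-mediated Cloke–Wilson rearrangement) and the acid-induced spirolactonisation of cyclic enol ethers that carry a tert-butyl ester. Ring C closes by 5-exo O-allylation of the enolate at the allyl terminus C8, and ring D by 5-exo-trig addition of the ester carbonyl oxygen to the C11 oxocarbenium ion. C8 is fixed by net retention (double inversion) from the trans-cyclopropane, and trans-8,9 is also the thermodynamic outcome if the allylnickel species equilibrates; C10 and C11 are set under thermodynamic (Curtin–Hammett) control, because kinetic protonation anti to the C9 substituent would give the 10-epimer but proton exchange at C10 and re-ionisation of the acylal at C11 remain open under the acid, and the favoured isomer should have ethyl trans to the C9 substituent and the C12 carbon anti to ethyl. The step needs cleavage of C8–C10 and not C9–C10, which the alkenyl donor on C8 secures because only C8 can become an allyl terminus, and O- rather than C-attack of the enolate, which is secured because C-attack only regenerates the cyclopropane while the five-membered enol ether is drained irreversibly by the acid stage.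

**Step 14**
Reactants: 20 alkenyl benzyl ether spiro lactone
Product: 21 saturated primary alcohol (C5–OH)
Conditions: H2 (1 atm), Pd/C, EtOAc–EtOH, 25 °C
Reagents that add atoms: none
Why: Heterogeneous hydrogenation saturates the C6–C7 alkene (removing the allylic ether system) and hydrogenolyses the benzyl ether in the same operation; no stereocentre is affected.

**Step 15**
Reactants: 21 primary alcohol
Product: 22 primary chloride (C5–Cl)
Conditions: PPh3, NCS, CH2Cl2, 0 → 25 °C
Reagents that add atoms: N-chlorosuccinimide, O=C1CCC(=O)N1Cl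
Why: Appel-type chlorination (chlorophosphonium activation, SN2) should convert the primary alcohol selectively, the hindered secondary C12 hydroxyl reacting much more slowly.

**Step 16**
Reactants: 22 TBDPS ether
Product: 23 primary alcohol at C2
Conditions: HF·pyridine, pyridine, THF, 0 → 25 °C
Reagents that add atoms: none
Why: Fluoride-mediated desilylation under mildly acidic conditions that the ketal-lactone, carbamate and alkyl chloride tolerate.

**Step 17**
Reactants: 23 primary alcohol
Product: 24 primary iodide at C2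
Conditions: I2, PPh3, imidazole, CH2Cl2, 0 °C
Reagents that add atoms: iodine, II
Why: Appel-type iodination (SN2 on the alkoxyphosphonium ion) of the primary alcohol; the alkyl chloride and the hindered secondary alcohol should remain.

**Step 18**
Reactants: 25 (2S,4S)-4-methylglutamic acid
Product: 26 (2S,4S)-4-methyl-5-oxooxolane-2-carboxylic acid
Conditions: NaNO2, aq. HCl, 0 → 25 °C
Reagents that add atoms: none
Why: Diazotisation of the α-amino acid with double inversion (α-lactone, then attack of the γ-carboxyl) gives the γ-lactone with net retention, so C18 stays S and cis to the C20 methyl group.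

**Step 19**
Reactants: 26 lactone acid
Product: 27 S-ethyl (2S,4S)-4-methyl-5-oxooxolane-2-carbothioate
Conditions: EtSH, DCC, DMAP (5 mol %), CH2Cl2, 0 → 25 °C
Reagents that add atoms: ethanethiol, CCS
Why: Steglich-type carbodiimide thioesterification gives the acyl donor for the Fukuyama coupling under conditions mild enough to keep C18.

**Step 20**
Reactants: 24 alkyl iodide; 27 thioester
Product: 29 Boc-amino ketone chloride carrying ring E, via alkylzinc iodide 28 (not isolated)
Conditions: Zn dust (activated), DMF, 25 °C; then 27, PdCl2(PPh3)2 (5 mol %), PhMe, 25 °C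
Reagents that add atoms: none
Why: Zinc inserts into the C–I bond only (the alkyl chloride is inert) and the alkylzinc iodide undergoes Fukuyama coupling with the thioester, a ketone synthesis that tolerates lactones, the ketal, carbamate N–H and the hindered hydroxyl and should not epimerise C18.

**Step 21**
Reactants: 29 Boc-amino ketone chloride
Product: 32 CNP0272443.1, via ammonium trifluoroacetate 30 (not isolated), via cyclic imine 31 (not isolated)
Conditions: TFA, CH2Cl2, 0 °C; evaporate; i-Pr2NEt, NaI (20 mol %), 4 Å MS, MeCN, 25 → 60 °C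
Reagents that add atoms: none
Why: Acidolysis of the Boc group frees the primary amine, which condenses with the C3 ketone to the five-membered cyclic imine (ring A); iodide-assisted intramolecular N-alkylation by C5–Cl (7-exo-tet, ring B) gives the bicyclic iminium ion and deprotonation at C2 should deliver the endocyclic enamine without touching a stereocentre.

**Compound list**
1 | 3-(tert-butyldiphenylsilyloxy)propanal | O=CCCO[Si](c1ccccc1)(c1ccccc1)C(C)(C)C | starting material
2 | (S)-2-methylpropane-2-sulfinamide | CC(C)(C)[S@](=O)N | starting material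
3 | (S,E)-N-[3-(tert-butyldiphenylsilyloxy)propylidene]-2-methylpropane-2-sulfinamide | CC(C)(C)[S@](=O)/N=C/CCO[Si](c1ccccc1)(c1ccccc1)C(C)(C)C | intermediate
4 | (S)-N-[(3S)-5-(tert-butyldiphenylsilyloxy)pent-1-en-3-yl]-2-methylpropane-2-sulfinamide | C=C[C@@H](N[S@@](=O)C(C)(C)C)CCO[Si](c1ccccc1)(c1ccccc1)C(C)(C)C | intermediate
5 | (3S)-5-(tert-butyldiphenylsilyloxy)pent-1-en-3-aminium chloride | C=C[C@@H]([NH3+])CCO[Si](c1ccccc1)(c1ccccc1)C(C)(C)C.[Cl-] | intermediate
6 | tert-butyl N-[(3S)-5-(tert-butyldiphenylsilyloxy)pent-1-en-3-yl]carbamate | C=C[C@@H](NC(=O)OC(C)(C)C)CCO[Si](c1ccccc1)(c1ccccc1)C(C)(C)C | intermediate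
7 | 2-methylidenebutanoyl chloride (2-ethylacryloyl chloride) | CCC(=C)C(=O)Cl | starting material
8 | tert-butyl N-[(3S)-5-(tert-butyldiphenylsilyloxy)pent-1-en-3-yl]-N-(2-methylidenebutanoyl)carbamate | C=C[C@@H](N(C(=O)OC(C)(C)C)C(=O)C(=C)CC)CCO[Si](c1ccccc1)(c1ccccc1)C(C)(C)C | intermediate
9 | tert-butyl (5S)-5-[2-(tert-butyldiphenylsilyloxy)ethyl]-3-ethyl-2-oxo-2,5-dihydro-1H-pyrrole-1-carboxylate | CCC1=C[C@H](CCO[Si](c2ccccc2)(c2ccccc2)C(C)(C)C)N(C(=O)OC(C)(C)C)C1=O | intermediate
10 | (E)-1,4-dibromobut-2-ene | BrC/C=C/CBr | starting material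
11 | (E)-1-(benzyloxy)-4-bromobut-2-ene | BrC/C=C/COCc1ccccc1 | intermediate
12 | 1-[(E)-4-(benzyloxy)but-2-en-1-yl]thiolan-1-ium bromide | C(/C=C/COCc1ccccc1)[S+]1CCCC1.[Br-] | intermediate
13 | tert-butyl (1S,4S,5R,6R)-6-[(E)-3-(benzyloxy)prop-1-en-1-yl]-4-[2-(tert-butyldiphenylsilyloxy)ethyl]-1-ethyl-2-oxo-3-azabicyclo[3.1.0]hexane-3-carboxylate | CC[C@@]12C(=O)N(C(=O)OC(C)(C)C)[C@@H](CCO[Si](c3ccccc3)(c3ccccc3)C(C)(C)C)[C@@H]1[C@H]2/C=C/COCc1ccccc1 | intermediate
14 | tert-butyl N-[(1S)-1-[(1R,2S,3R)-2-acetyl-3-[(E)-3-(benzyloxy)prop-1-en-1-yl]-2-ethylcyclopropyl]-3-(tert-butyldiphenylsilyloxy)propyl]carbamate | CC[C@@]1(C(C)=O)[C@H]([C@@H](NC(=O)OC(C)(C)C)CCO[Si](c2ccccc2)(c2ccccc2)C(C)(C)C)[C@H]1/C=C/COCc1ccccc1 | intermediate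
15 | tert-butyl (R)-2-hydroxypropanoate | C[C@@H](O)C(=O)OC(C)(C)C | starting material
16 | tert-butyl (R)-2-(trifluoromethylsulfonyloxy)propanoate | C[C@@H](OS(=O)(=O)C(F)(F)F)C(=O)OC(C)(C)C | intermediate
17 | tert-butyl (2R)-4-[(1S,2R,3R)-3-[(E)-3-(benzyloxy)prop-1-en-1-yl]-2-[(1S)-1-(tert-butoxycarbonylamino)-3-(tert-butyldiphenylsilyloxy)propyl]-1-ethylcyclopropyl]-2-methyl-4-oxobutanoate | CC[C@@]1(C(=O)C[C@@H](C)C(=O)OC(C)(C)C)[C@H]([C@@H](NC(=O)OC(C)(C)C)CCO[Si](c2ccccc2)(c2ccccc2)C(C)(C)C)[C@H]1/C=C/COCc1ccccc1 | intermediate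
18 | tert-butyl (2R,3R)-4-[(1S,2R,3R)-3-[(E)-3-(benzyloxy)prop-1-en-1-yl]-2-[(1S)-1-(tert-butoxycarbonylamino)-3-(tert-butyldiphenylsilyloxy)propyl]-1-ethylcyclopropyl]-3-hydroxy-2-methyl-4-oxobutanoate | CC[C@@]1(C(=O)[C@H](O)[C@@H](C)C(=O)OC(C)(C)C)[C@H]([C@@H](NC(=O)OC(C)(C)C)CCO[Si](c2ccccc2)(c2ccccc2)C(C)(C)C)[C@H]1/C=C/COCc1ccccc1 | intermediate
19 | tert-butyl (2R,3R)-3-[(4R,5R)-5-[(E)-3-(benzyloxy)prop-1-en-1-yl]-4-[(1S)-1-(tert-butoxycarbonylamino)-3-(tert-butyldiphenylsilyloxy)propyl]-3-ethyl-4,5-dihydrofuran-2-yl]-3-hydroxy-2-methylpropanoate | CCC1=C([C@H](O)[C@@H](C)C(=O)OC(C)(C)C)O[C@H](/C=C/COCc2ccccc2)[C@H]1[C@@H](NC(=O)OC(C)(C)C)CCO[Si](c1ccccc1)(c1ccccc1)C(C)(C)C | intermediate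
20 | tert-butyl N-[(1S)-1-[(3R,4R,5R,7R,8R,9S)-7-[(E)-3-(benzyloxy)prop-1-en-1-yl]-9-ethyl-4-hydroxy-3-methyl-2-oxo-1,6-dioxaspiro[4.4]nonan-8-yl]-3-(tert-butyldiphenylsilyloxy)propyl]carbamate | CC[C@H]1[C@H]([C@@H](NC(=O)OC(C)(C)C)CCO[Si](c2ccccc2)(c2ccccc2)C(C)(C)C)[C@@H](/C=C/COCc2ccccc2)O[C@@]12OC(=O)[C@H](C)[C@H]2O | intermediate
21 | tert-butyl N-[(1S)-1-[(3R,4R,5R,7R,8R,9S)-9-ethyl-4-hydroxy-7-(3-hydroxypropyl)-3-methyl-2-oxo-1,6-dioxaspiro[4.4]nonan-8-yl]-3-(tert-butyldiphenylsilyloxy)propyl]carbamate | CC[C@H]1[C@H]([C@@H](NC(=O)OC(C)(C)C)CCO[Si](c2ccccc2)(c2ccccc2)C(C)(C)C)[C@@H](CCCO)O[C@@]12OC(=O)[C@H](C)[C@H]2O | intermediate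
22 | tert-butyl N-[(1S)-1-[(3R,4R,5R,7R,8R,9S)-7-(3-chloropropyl)-9-ethyl-4-hydroxy-3-methyl-2-oxo-1,6-dioxaspiro[4.4]nonan-8-yl]-3-(tert-butyldiphenylsilyloxy)propyl]carbamate | CC[C@H]1[C@H]([C@@H](NC(=O)OC(C)(C)C)CCO[Si](c2ccccc2)(c2ccccc2)C(C)(C)C)[C@@H](CCCCl)O[C@@]12OC(=O)[C@H](C)[C@H]2O | intermediate
23 | tert-butyl N-[(1S)-1-[(3R,4R,5R,7R,8R,9S)-7-(3-chloropropyl)-9-ethyl-4-hydroxy-3-methyl-2-oxo-1,6-dioxaspiro[4.4]nonan-8-yl]-3-hydroxypropyl]carbamate | CC[C@H]1[C@H]([C@@H](NC(=O)OC(C)(C)C)CCO)[C@@H](CCCCl)O[C@@]12OC(=O)[C@H](C)[C@H]2O | intermediate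
24 | tert-butyl N-[(1S)-1-[(3R,4R,5R,7R,8R,9S)-7-(3-chloropropyl)-9-ethyl-4-hydroxy-3-methyl-2-oxo-1,6-dioxaspiro[4.4]nonan-8-yl]-3-iodopropyl]carbamate | CC[C@H]1[C@H]([C@@H](NC(=O)OC(C)(C)C)CCI)[C@@H](CCCCl)O[C@@]12OC(=O)[C@H](C)[C@H]2O | intermediate
25 | (2S,4S)-4-methylglutamic acid | OC(=O)[C@@H](N)C[C@H](C)C(O)=O | starting material
26 | (2S,4S)-4-methyl-5-oxooxolane-2-carboxylic acid | OC(=O)[C@@H]1C[C@H](C)C(=O)O1 | intermediate
27 | S-ethyl (2S,4S)-4-methyl-5-oxooxolane-2-carbothioate | CCSC(=O)[C@@H]1C[C@H](C)C(=O)O1 | intermediate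
28 | [(3S)-3-(tert-butoxycarbonylamino)-3-[(3R,4R,5R,7R,8R,9S)-7-(3-chloropropyl)-9-ethyl-4-hydroxy-3-methyl-2-oxo-1,6-dioxaspiro[4.4]nonan-8-yl]propyl]zinc iodide | CC[C@H]1[C@H]([C@@H](NC(=O)OC(C)(C)C)CC[Zn]I)[C@@H](CCCCl)O[C@@]12OC(=O)[C@H](C)[C@H]2O | intermediate
29 | tert-butyl N-[(1S)-1-[(3R,4R,5R,7R,8R,9S)-7-(3-chloropropyl)-9-ethyl-4-hydroxy-3-methyl-2-oxo-1,6-dioxaspiro[4.4]nonan-8-yl]-4-[(2S,4S)-4-methyl-5-oxooxolan-2-yl]-4-oxobutyl]carbamate | CC[C@H]1[C@H]([C@@H](NC(=O)OC(C)(C)C)CCC(=O)[C@@H]2C[C@H](C)C(=O)O2)[C@@H](CCCCl)O[C@@]12OC(=O)[C@H](C)[C@H]2O | intermediate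
30 | (1S)-1-[(3R,4R,5R,7R,8R,9S)-7-(3-chloropropyl)-9-ethyl-4-hydroxy-3-methyl-2-oxo-1,6-dioxaspiro[4.4]nonan-8-yl]-4-[(2S,4S)-4-methyl-5-oxooxolan-2-yl]-4-oxobutan-1-aminium trifluoroacetate | CC[C@H]1[C@H]([C@@H]([NH3+])CCC(=O)[C@@H]2C[C@H](C)C(=O)O2)[C@@H](CCCCl)O[C@@]12OC(=O)[C@H](C)[C@H]2O.[O-]C(=O)C(F)(F)F | intermediate
31 | (3R,4R,5R,7R,8R,9S)-7-(3-chloropropyl)-9-ethyl-4-hydroxy-3-methyl-8-[(2S)-5-[(2S,4S)-4-methyl-5-oxooxolan-2-yl]-3,4-dihydro-2H-pyrrol-2-yl]-1,6-dioxaspiro[4.4]nonan-2-one | CC[C@H]1[C@H]([C@@H]2CCC([C@@H]3C[C@H](C)C(=O)O3)=N2)[C@@H](CCCCl)O[C@@]12OC(=O)[C@H](C)[C@H]2O | intermediate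
32 | CNP0272443.1: (8R,9R,9aS,10S,11R,12R,13R,18S,20S)-pentacycle with 2-pyrroline ring A and azepane ring B, trans-fused tetrahydrofuran ring C, spiro 12-hydroxy-13-methyl γ-lactone ring D at C11, ethyl on C10, and a (18S,20S)-20-methyl γ-lactone ring E on C3 | CC[C@H]1[C@H]2[C@@H](CCCN3C([C@@H]4C[C@H](C)C(=O)O4)=CC[C@@H]23)O[C@@]12OC(=O)[C@H](C)[C@H]2O | target

**Step count**
Total: 21 steps. Longest linear sequence: 16 steps (1 → 3 → 4 → 6 → 8 → 9 → 13 → 14 → 17 → 18 → 20 → 21 → 22 → 23 → 24 → 29 → 32).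

**Three steps most likely to fail**

Step 13. The nickel stage may stall because zerovalent nickel binds the hindered 1,2-disubstituted alkenyl donor weakly, or the allylnickel intermediate may lose benzyl oxide by 1,4-elimination. A slow acid stage would in addition leave the kinetic 10-epimer, which is answered by longer equilibration. Fallback: the route is left at 18. Ethenolysis (ethene, second-generation Hoveyda–Grubbs catalyst, CH2Cl2, 40 °C) should give the terminal vinylcyclopropyl ketol F1, the substrate type with the closest precedent for the nickel-catalysed ring expansion. The same two-stage protocol should convert it into the 7-vinyl spiro lactone F2. Cross-metathesis of F2 with allyl benzyl ether (second-generation Grubbs catalyst, CH2Cl2, 40 °C) restores the E-benzyloxypropenyl group, and the route is rejoined at 20.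

Step 12. Facial selectivity may be poor in the oxidation of an acyclic enolate whose only control element is the neighbouring C13 centre. Fallback: the route is left at 17. The oxidation is run as written and the (12S)-epimer F3 is inverted and not discarded. Mitsunobu reaction (4-nitrobenzoic acid, PPh3, DIAD, PhMe, 0 °C) should give the (12R)-4-nitrobenzoate F4. Mild methanolysis (K2CO3, MeOH, 0 °C) then rejoins the route at 18.

Step 8. The functionalised ylide may decompose by 1,4-elimination of benzyl oxide, the lactam may be deprotonated at C9a by the basic ylide, and exo selectivity next to the quaternary centre may be low. Fallback: the route is left at 9. The parent allyl ylide, generated from 1-allylthiolan-1-ium bromide F5 (allyl bromide and tetrahydrothiophene; then LiHMDS, THF, −78 °C), should give the 6-vinyl bicyclic lactam F6. Cross-metathesis of F6 with allyl benzyl ether (second-generation Hoveyda–Grubbs catalyst, CH2Cl2, 40 °C) installs the E-benzyloxypropenyl group, and the route is rejoined at 13.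

**Further compounds**
F1 | step 13 | tert-butyl (2R,3R)-4-[(1S,2R,3R)-2-[(1S)-1-(tert-butoxycarbonylamino)-3-(tert-butyldiphenylsilyloxy)propyl]-3-ethenyl-1-ethylcyclopropyl]-3-hydroxy-2-methyl-4-oxobutanoate | CC[C@@]1(C(=O)[C@H](O)[C@@H](C)C(=O)OC(C)(C)C)[C@H]([C@@H](NC(=O)OC(C)(C)C)CCO[Si](c2ccccc2)(c2ccccc2)C(C)(C)C)[C@H]1C=C
F2 | step 13 | tert-butyl N-[(1S)-1-[(3R,4R,5R,7R,8R,9S)-7-ethenyl-9-ethyl-4-hydroxy-3-methyl-2-oxo-1,6-dioxaspiro[4.4]nonan-8-yl]-3-(tert-butyldiphenylsilyloxy)propyl]carbamate | CC[C@H]1[C@H]([C@@H](NC(=O)OC(C)(C)C)CCO[Si](c2ccccc2)(c2ccccc2)C(C)(C)C)[C@@H](C=C)O[C@@]12OC(=O)[C@H](C)[C@H]2O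
F3 | step 12 | tert-butyl (2R,3S)-4-[(1S,2R,3R)-3-[(E)-3-(benzyloxy)prop-1-en-1-yl]-2-[(1S)-1-(tert-butoxycarbonylamino)-3-(tert-butyldiphenylsilyloxy)propyl]-1-ethylcyclopropyl]-3-hydroxy-2-methyl-4-oxobutanoate (12-epimer of 18) | CC[C@@]1(C(=O)[C@@H](O)[C@@H](C)C(=O)OC(C)(C)C)[C@H]([C@@H](NC(=O)OC(C)(C)C)CCO[Si](c2ccccc2)(c2ccccc2)C(C)(C)C)[C@H]1/C=C/COCc1ccccc1
F4 | step 12 | 4-nitrobenzoate of 18 at the C12 hydroxyl (12R) | CC[C@@]1(C(=O)[C@H](OC(=O)c2ccc(cc2)[N+](=O)[O-])[C@@H](C)C(=O)OC(C)(C)C)[C@H]([C@@H](NC(=O)OC(C)(C)C)CCO[Si](c2ccccc2)(c2ccccc2)C(C)(C)C)[C@H]1/C=C/COCc1ccccc1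
F5 | step 8 | 1-(prop-2-en-1-yl)thiolan-1-ium bromide | C=CC[S+]1CCCC1.[Br-]
F6 | step 8 | tert-butyl (1S,4S,5R,6R)-6-ethenyl-4-[2-(tert-butyldiphenylsilyloxy)ethyl]-1-ethyl-2-oxo-3-azabicyclo[3.1.0]hexane-3-carboxylate | CC[C@@]12C(=O)N(C(=O)OC(C)(C)C)[C@@H](CCO[Si](c3ccccc3)(c3ccccc3)C(C)(C)C)[C@@H]1[C@H]2C=C
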